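**Plan**
1. Numbering: oxane O1, C2 (hemiketal), C3 (CHBr), C4, C5, C6 (OCH2); side chain C1' (CH3), C2' (C–Cl), C3'=C4'(Br).
2. Retrosynthetic cuts, in order: C3–Br and C2–OH (to the C2=C3 enol ether); O1–C2 (to a C6 alcohol and a masked C2 ketone); C3'=C4' (to a C3' lactol and bromoform); the C2 ketone (to a terminal alkene); O1–C3' (γ-lactone to cyclobutanone); last, C2'–C5 together with C3'–C6.
3. Enabling feature: C1'–C2'(Cl)–C3' holds the atoms of chloro(methyl)ketene, and the chain from C6 to the C2 methyl is hexa-1,5-diene. O1 sits between C6 and the carbon next to C2', so a temporary C3'–C6 bond puts the acyclic neighbours C2' and C5 side by side in a four-membered ring C3'–C2'–C5–C6.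
4. Forward order of rings: cyclobutanone (step 2); expansion to the γ-lactone O1–C3'–C2'–C5–C6 (step 3); opening of that ring by olefination at C3' (step 7); closure of the oxane O1–C2–C3–C4–C5–C6 (step 8).
5. Stereochemistry: C2' and C5 arise together in the cycloaddition (relative: approach past Cl; absolute: C2-symmetric (2R,5R)-pyrrolidine). The E alkene comes from the chromium olefination, C3 from bromide-exchange equilibration to the equatorial bromide, and C2 from the anomeric equilibrium of the hemiketal.

Key step: step 2

Assumption: the quadrant model in step 2 is taken to predict the sense of induction of the (2R,5R)-amine correctly; if the opposite sense were found, the commercial (2S,5S)-amine would replace 2 with nothing else changed.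

**Step 1**
Reactants: 1 2-chloropropanoyl chloride (racemic); 2 (2R,5R)-2,5-dimethylpyrrolidine
Product: 3 2-chloro-1-[(2R,5R)-2,5-dimethylpyrrolidin-1-yl]propan-1-one (both α-epimers)
Conditions: Et3N, CH2Cl2, 0 °C → rt
Reagents that add atoms: none
Why: Schotten–Baumann-type N-acylation of a secondary amine by an acid chloride is reliable even for this hindered pyrrolidine, and the configuration of the α-carbon does not matter because that carbon becomes sp2 in step 2.

**Step 2**
Reactants: 3 2-chloro-1-[(2R,5R)-2,5-dimethylpyrrolidin-1-yl]propan-1-one; 4 hexa-1,5-diene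
Product: 7 (2S,3R)-3-(but-3-en-1-yl)-2-chloro-2-methylcyclobutan-1-one, via keteniminium triflate 5 (not isolated), via cyclobutaniminium triflate 6 (not isolated)
Conditions: Tf2O (1.1 equiv), 2,4,6-collidine (1.2 equiv), 4 (5 equiv), CH2Cl2, −20 → 40 °C; then H2O, 40 °C
Reagents that add atoms: water, O; triflic anhydride, O=S(=O)(OS(=O)(=O)C(F)(F)F)C(F)(F)F (counter-ion of 5 and 6 only)
Why: Proposed new method: O-triflation of 3 and removal of the chlorine-acidified α-proton by collidine should give the chloro(methyl)keteniminium ion 5, one species only because the C2-symmetric amine makes its two nitrogen substituents equivalent; what has not been shown is this α-chloro, auxiliary-bearing cumulene in combination with an unactivated 1-alkene. The nucleophilic CH2 terminus C6 of one double bond of 4 attacks the central carbon C3' in the plane that holds CH3 and Cl, positive charge builds up on the more substituted C5, and C5 bonds to the enamine-like C2' before a free cation can form, so that the ring C3'–C2'–C5–C6 closes by a one-step, unequally advanced [2+2] cycloaddition, the closest known reaction types being the keteniminium–alkene cycloaddition of 2,5-dimethylpyrrolidine amides and the thermal cycloaddition of chloro(methyl)ketene. The relative configuration of C2' and C5 is set by the approach: the alkene comes in past chlorine, the smaller substituent, and turns its chain away from it, which after ring closure leaves CH3 cis and Cl trans to the butenyl group. The absolute configuration is set by the auxiliary: on the chlorine side one of the two quadrants is filled by a ring methyl group of the (2R,5R)-amine, so C5 should reach C2' through the open quadrant and give the (2S,3R) ketone. The step needs regioselectivity (secured by the polarisation of the terminal alkene, C6 to C3'), single addition (secured by the excess of volatile 4) and ring closure faster than capture of C5 by the second double bond (secured by the near-concerted bond formation). Hydrolysis of 6 in plain water, not hydroxide, avoids semibenzilic ring contraction of the α-chloro iminium salt and gives back 2.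

**Step 3**
Reactants: 7 (2S,3R)-3-(but-3-en-1-yl)-2-chloro-2-methylcyclobutan-1-one
Product: 8 (3S,4R)-4-(but-3-en-1-yl)-3-chloro-3-methyloxolan-2-one
Conditions: 30% aq. H2O2, AcOH, 0 °C → rt
Reagents that add atoms: hydrogen peroxide, OO
Why: Baeyer–Villiger oxidation of a strained cyclobutanone runs under these mild acidic conditions without touching a monosubstituted alkene, and because the electron-poor chlorine-bearing C2' migrates much less readily than C6H2 (as known for α-chlorocyclobutanones), O1 should enter between C3' and C6 with both stereocentres untouched, base being avoided since it would contract the ring.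

**Step 4**
Reactants: 8 (3S,4R)-4-(but-3-en-1-yl)-3-chloro-3-methyloxolan-2-one
Product: 9 (3S,4R)-3-chloro-3-methyl-4-(3-oxobutyl)oxolan-2-one
Conditions: PdCl2 (10 mol %), CuCl (30 mol %), O2 (1 atm), DMF–H2O 7:1, rt
Reagents that add atoms: water, O (O2, O=O, is the terminal oxidant and ends as water)
Why: Tsuji–Wacker oxidation turns the terminal alkene with Markovnikov selectivity into the methyl ketone C2(=O)CH3, and the weakly acidic medium leaves the α-chloro lactone alone.

**Step 5**
Reactants: 9 (3S,4R)-3-chloro-3-methyl-4-(3-oxobutyl)oxolan-2-one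
Product: 10 (3S,4R)-3-chloro-4-(3,3-dimethoxybutyl)-3-methyloxolan-2-one
Conditions: HC(OMe)3, PPTS (cat.), MeOH, rt
Reagents that add atoms: trimethyl orthoformate, COC(OC)OC
Why: Acid-catalysed ketalisation driven by the orthoformate as water scavenger masks the ketone against the hydride of step 6, the dimethyl ketal being chosen because it can later leave as two molecules of volatile methanol.

**Step 6**
Reactants: 10 (3S,4R)-3-chloro-4-(3,3-dimethoxybutyl)-3-methyloxolan-2-one
Product: 11 (3S,4R)-3-chloro-4-(3,3-dimethoxybutyl)-3-methyloxolan-2-ol (anomers)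
Conditions: i-Bu2AlH (1.1 equiv), CH2Cl2, −78 °C; aq. potassium sodium tartrate
Reagents that add atoms: none
Why: Partial reduction of a γ-lactone with i-Bu2AlH at −78 °C stops at the tetrahedral aluminium hemiacetal, which gives the lactol on work-up, ketal and tertiary chloride being inert at this temperature.

**Step 7**
Reactants: 11 (3S,4R)-3-chloro-4-(3,3-dimethoxybutyl)-3-methyloxolan-2-ol; 12 bromoform
Product: 13 (2R,3S,4E)-5-bromo-3-chloro-2-(3,3-dimethoxybutyl)-3-methylpent-4-en-1-ol
Conditions: CrBr2 (8 equiv), CHBr3 (2.5 equiv), THF, 0 °C → rt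
Reagents that add atoms: bromoform 12, BrC(Br)Br (listed above as reactant)
Why: In the Takai olefination the geminal dichromium species formed from CHBr3 and divalent chromium adds to the open hydroxy-aldehyde tautomer of 11 and eliminates with the bulky quaternary C2' and bromine apart, which should give the E bromoalkene and free the C6 hydroxyl, while CrBr2 in place of CrCl2 keeps chloride out of the new vinyl halide.

**Step 8**
Reactants: 13 (2R,3S,4E)-5-bromo-3-chloro-2-(3,3-dimethoxybutyl)-3-methylpent-4-en-1-ol
Product: 15 (3R)-3-[(2S,3E)-4-bromo-2-chlorobut-3-en-2-yl]-6-methyl-3,4-dihydro-2H-pyran, via cyclic methyl ketal 14 (not isolated)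
Conditions: PPTS (10 mol %), 5 Å MS, PhMe, 90 °C
Reagents that add atoms: none
Why: Acid-catalysed transketalisation closes the oxane by 6-exo attack of the C6 hydroxyl on the C2 oxocarbenium ion, and loss of the second methanol under equilibrating conditions (ketal-to-enol-ether elimination) should give the more substituted endocyclic C2=C3 enol ether rather than the exocyclic isomer, the weak acid in an apolar solvent sparing the tertiary allylic chloride.

**Step 9**
Reactants: 15 (3R)-3-[(2S,3E)-4-bromo-2-chlorobut-3-en-2-yl]-6-methyl-3,4-dihydro-2H-pyran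
Product: 16 (2R,3R,5R)-3-bromo-5-[(2S,3E)-4-bromo-2-chlorobut-3-en-2-yl]-2-methyloxan-2-ol (axial bromide, expected main C3 epimer; the other epimer is already 17 and the mixture is carried on)
Conditions: NBS (1.05 equiv), THF–H2O 4:1, 0 °C
Reagents that add atoms: N-bromosuccinimide, O=C1CCC(=O)N1Br; water, O
Why: In this hydroxybromination of an enol ether the electron-rich C2=C3 bond reacts far faster than the bromoalkene, bromine must go to C3 and water to the oxocarbenium carbon C2, stereoelectronically preferred axial attack on the half-chair with the C5 group equatorial is expected to favour the (3R) bromide, and C2 settles by ring–chain equilibrium with OH axial (anomeric effect) and CH3 equatorial.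

**Step 10**
Reactants: 16 (2R,3R,5R)-3-bromo-5-[(2S,3E)-4-bromo-2-chlorobut-3-en-2-yl]-2-methyloxan-2-ol (crude mixture with 17)
Product: 17 (2R,3S,5R)-3-bromo-5-[(2S,3E)-4-bromo-2-chlorobut-3-en-2-yl]-2-methyloxan-2-ol (target)
Conditions: Bu4NBr (0.5 equiv), CH2Cl2, rt
Reagents that add atoms: tetrabutylammonium bromide, CCCC[N+](CCCC)(CCCC)CCCC.[Br-]
Why: In this halide-exchange epimerisation of an α-bromo ketone the small share of open-chain tautomer undergoes degenerate SN2 displacement by bromide with inversion at C3, so both epimers drain into the equilibrium mixture, in which 17 should prevail because its chair holds Br, CH3 and the C5 group equatorial, lacks the syn-axial Br/H5 contact of 16 and allows an O–H···Br hydrogen bond in the apolar medium, remaining 16 being separated and resubmitted.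

**Compound list**
1 | 2-chloropropanoyl chloride (racemic) | CC(Cl)C(=O)Cl | starting material
2 | (2R,5R)-2,5-dimethylpyrrolidine | C[C@@H]1CC[C@@H](C)N1 | starting material
3 | 2-chloro-1-[(2R,5R)-2,5-dimethylpyrrolidin-1-yl]propan-1-one | CC(Cl)C(=O)N1[C@H](C)CC[C@H]1C | intermediate
4 | hexa-1,5-diene | C=CCCC=C | starting material
5 | (2R,5R)-1-(2-chloroprop-1-en-1-ylidene)-2,5-dimethylpyrrolidinium triflate | CC(Cl)=C=[N+]1[C@H](C)CC[C@H]1C.[O-]S(=O)(=O)C(F)(F)F | intermediate (not isolated)
6 | (2R,5R)-1-[(2S,3R)-3-(but-3-en-1-yl)-2-chloro-2-methylcyclobutylidene]-2,5-dimethylpyrrolidinium triflate | C[C@@]1(Cl)C(=[N+]2[C@H](C)CC[C@H]2C)C[C@H]1CCC=C.[O-]S(=O)(=O)C(F)(F)F | intermediate (not isolated)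
7 | (2S,3R)-3-(but-3-en-1-yl)-2-chloro-2-methylcyclobutan-1-one (CH3 cis, Cl trans to the chain) | C[C@@]1(Cl)C(=O)C[C@H]1CCC=C | intermediate
8 | (3S,4R)-4-(but-3-en-1-yl)-3-chloro-3-methyloxolan-2-one | C[C@@]1(Cl)C(=O)OC[C@H]1CCC=C | intermediate
9 | (3S,4R)-3-chloro-3-methyl-4-(3-oxobutyl)oxolan-2-one | C[C@@]1(Cl)C(=O)OC[C@H]1CCC(C)=O | intermediate
10 | (3S,4R)-3-chloro-4-(3,3-dimethoxybutyl)-3-methyloxolan-2-one | C[C@@]1(Cl)C(=O)OC[C@H]1CCC(C)(OC)OC | intermediate
11 | (3S,4R)-3-chloro-4-(3,3-dimethoxybutyl)-3-methyloxolan-2-ol (anomers) | C[C@@]1(Cl)C(O)OC[C@H]1CCC(C)(OC)OC | intermediate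
12 | bromoform | BrC(Br)Br | starting material
13 | (2R,3S,4E)-5-bromo-3-chloro-2-(3,3-dimethoxybutyl)-3-methylpent-4-en-1-ol | C[C@@](Cl)(/C=C/Br)[C@@H](CO)CCC(C)(OC)OC | intermediate
14 | (2R,5R)-5-[(2S,3E)-4-bromo-2-chlorobut-3-en-2-yl]-2-methoxy-2-methyloxane (OMe axial) | C[C@@](Cl)(/C=C/Br)[C@H]1CO[C@@](C)(OC)CC1 | intermediate (not isolated)
15 | (3R)-3-[(2S,3E)-4-bromo-2-chlorobut-3-en-2-yl]-6-methyl-3,4-dihydro-2H-pyran | C[C@@](Cl)(/C=C/Br)[C@H]1COC(C)=CC1 | intermediate
16 | (2R,3R,5R)-3-bromo-5-[(2S,3E)-4-bromo-2-chlorobut-3-en-2-yl]-2-methyloxan-2-ol (Br axial, trans to the C5 group) | C[C@@](Cl)(/C=C/Br)[C@H]1CO[C@@](C)(O)[C@H](Br)C1 | intermediate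
17 | (2R,3S,5R)-3-bromo-5-[(2S,3E)-4-bromo-2-chlorobut-3-en-2-yl]-2-methyloxan-2-ol (Br equatorial, cis to the C5 group; OH axial) | C[C@@](Cl)(/C=C/Br)[C@H]1CO[C@@](C)(O)[C@@H](Br)C1 | target

**Total step count:** 10. **Longest linear sequence:** 10 (from 1 or 2 to 17).

**Steps most likely to fail**

**Step 2.**
- Chlorine and methyl differ little in size, so the alkene may pass either side and the C2'/C5 relationship would erode.
- The auxiliary may distinguish the two quadrants poorly.
- The activated α-chloro amide may lose HCl faster than an unactivated alkene traps it.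

The fallback sets out from 2 and 4 and returns at 7. It keeps the same two ring bonds but brings chlorine in afterwards, using known chemistry throughout. Amine 2 is acylated with propanoyl chloride to 1-[(2R,5R)-2,5-dimethylpyrrolidin-1-yl]propan-1-one F1. Activation with Tf2O and collidine in the presence of excess 4, a documented substrate class for this auxiliary, gives the 2-methylcyclobutaniminium triflate F2. Water hydrolyses it to (2R,3R)-3-(but-3-en-1-yl)-2-methylcyclobutan-1-one F3, whose C2 configuration is of no consequence. TMSOTf and Et3N under equilibrating conditions give the more substituted trimethylsilyl enol ether F4. NCS in CH2Cl2 then delivers chlorine to C2' from the face away from the butenyl chain, which leads to 7 with CH3 cis and Cl trans.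

**Step 7.**
- The electron-poor α-chloro lactol may release too little open aldehyde. The dichromium reagent would then decay before it reacts.
- Divalent chromium would have time to attack the C–Cl bond reductively.

The fallback sets out from 10 and returns at 14, and it offers the reagent a free aldehyde. Excess i-Bu2AlH (−78 → 0 °C) reduces 10 to (2S,3R)-2-chloro-3-(3,3-dimethoxybutyl)-2-methylbutane-1,4-diol F5. One equivalent of TBSCl with imidazole silylates the less hindered, more nucleophilic C6 hydroxyl to give the C6 mono-TBS ether F6. Dess–Martin periodinane buffered with NaHCO3 gives the α-chloro aldehyde F7. The same CHBr3/CrBr2 olefination, now fast, gives the E-bromoalkene TBS ether F8. CSA in MeOH at rt then removes the primary silyl group and closes the ring to 14, which enters the elimination of step 8.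

**Step 10.**
- The energy gap between the two C3 epimers may be too small, so the equilibration would enrich the equatorial bromide only weakly.

The fallback sets out from 15 and returns at 17. It turns the kinetic axial preference into the right configuration through one invertive displacement.
- Dimethyldioxirane (acetone–CH2Cl2, −78 → 0 °C) attacks the same stereoelectronically preferred face and gives the 2,3-epoxide F9, with oxygen trans to the C5 group.
- Water added to the flask opens it to (2R,3R,5R)-5-[(2S,3E)-4-bromo-2-chlorobut-3-en-2-yl]-2-methyloxane-2,3-diol F10.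
- TBSCl and imidazole trap the primary hydroxyl of the open-chain tautomer as the (3R)-α-hydroxy ketone TBS ether F11, and the C3 epimers are separated at this stage.
- Tf2O and 2,6-lutidine at −78 °C give the α-keto triflate F12.
- One equivalent of Bu4NBr (−78 → −20 °C) displaces the triflate with inversion, much faster than any bromide exchange, to give the (3S)-α-bromo ketone TBS ether F13.
- HF·pyridine in THF frees the C6 hydroxyl, which closes to 17.

**Further compounds**
F1 | step 2 | 1-[(2R,5R)-2,5-dimethylpyrrolidin-1-yl]propan-1-one | CCC(=O)N1[C@H](C)CC[C@H]1C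
F2 | step 2 | (2R,5R)-1-[(2R,3R)-3-(but-3-en-1-yl)-2-methylcyclobutylidene]-2,5-dimethylpyrrolidinium triflate | C[C@H]1C(=[N+]2[C@H](C)CC[C@H]2C)C[C@H]1CCC=C.[O-]S(=O)(=O)C(F)(F)F
F3 | step 2 | (2R,3R)-3-(but-3-en-1-yl)-2-methylcyclobutan-1-one | C[C@H]1C(=O)C[C@H]1CCC=C
F4 | step 2 | {[(3R)-3-(but-3-en-1-yl)-2-methylcyclobut-1-en-1-yl]oxy}trimethylsilane | CC1=C(O[Si](C)(C)C)C[C@H]1CCC=C
F5 | step 7 | (2S,3R)-2-chloro-3-(3,3-dimethoxybutyl)-2-methylbutane-1,4-diol | C[C@@](Cl)(CO)[C@@H](CO)CCC(C)(OC)OC
F6 | step 7 | (2S,3R)-3-{[(tert-butyldimethylsilyl)oxy]methyl}-2-chloro-6,6-dimethoxy-2-methylheptan-1-ol | C[C@@](Cl)(CO)[C@@H](CO[Si](C)(C)C(C)(C)C)CCC(C)(OC)OC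
F7 | step 7 | (2S,3R)-3-{[(tert-butyldimethylsilyl)oxy]methyl}-2-chloro-6,6-dimethoxy-2-methylheptanal | C[C@@](Cl)(C=O)[C@@H](CO[Si](C)(C)C(C)(C)C)CCC(C)(OC)OC
F8 | step 7 | tert-butyldimethylsilyl ether of 13 at the C6 oxygen | C[C@@](Cl)(/C=C/Br)[C@@H](CO[Si](C)(C)C(C)(C)C)CCC(C)(OC)OC
F9 | step 10 | (1R,4R,6R)-4-[(2S,3E)-4-bromo-2-chlorobut-3-en-2-yl]-1-methyl-2,7-dioxabicyclo[4.1.0]heptane | C[C@@](Cl)(/C=C/Br)[C@H]1CO[C@]2(C)O[C@@H]2C1
F10 | step 10 | (2R,3R,5R)-5-[(2S,3E)-4-bromo-2-chlorobut-3-en-2-yl]-2-methyloxane-2,3-diol | C[C@@](Cl)(/C=C/Br)[C@H]1CO[C@@](C)(O)[C@H](O)C1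
F11 | step 10 | (3R,5R,6S,7E)-8-bromo-5-{[(tert-butyldimethylsilyl)oxy]methyl}-6-chloro-3-hydroxy-6-methyloct-7-en-2-one | C[C@@](Cl)(/C=C/Br)[C@@H](CO[Si](C)(C)C(C)(C)C)C[C@@H](O)C(C)=O
F12 | step 10 | (3R,5R,6S,7E)-8-bromo-5-{[(tert-butyldimethylsilyl)oxy]methyl}-6-chloro-6-methyl-2-oxooct-7-en-3-yl triflate | C[C@@](Cl)(/C=C/Br)[C@@H](CO[Si](C)(C)C(C)(C)C)C[C@@H](OS(=O)(=O)C(F)(F)F)C(C)=O
F13 | step 10 | (3S,5R,6S,7E)-3,8-dibromo-5-{[(tert-butyldimethylsilyl)oxy]methyl}-6-chloro-6-methyloct-7-en-2-one | C[C@@](Cl)(/C=C/Br)[C@@H](CO[Si](C)(C)C(C)(C)C)C[C@H](Br)C(C)=O
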